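**Retrosynthetic overview**

1. Target 25 ⇐ 24 by BCl3 cleavage of two O-benzyl groups and the chelated 5''-O-methyl group; 24 ⇐ 23 by oxidation of both C-4 carbinols, so the ketones appear last and C-3/C-3'' never meet base as α-carbonyl centres.
2. Pyran ring of the 5,7-dioxygenated trans half: aryl–O bond by Cu-catalysed etherification of triol 22 (retention at C-2); C-2 from aryl ketone 20 by 1,3-syn reduction; 20 from lactone 17 via Weinreb amide and aryl Grignard.
3. C-3–C-4 bond: anti aldol of the cis-fused lactone 12 with aldehyde 15 on its convex face, which sets C-3 relative to C-3''.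
4. Pyran ring of the 7-methoxy cis half: Cu-catalysed etherification of hydroxy lactone 10 (retention at C-2''), from keto lactone 9.
5. C-2''/C-3'': ketoreductase reduction with dynamic kinetic resolution of racemic diketo ester 7. Ring order: γ-lactone (step 4), pyran ring of the cis half (step 6), pyran ring of the trans half (step 12); the benzene rings are bought.

Locants: unprimed = 5,7-dihydroxy half (2S,3R, trans); double-primed = 5-hydroxy-7-methoxy half (2''S,3''S, cis).
Assumption: a ketoreductase from a commercial screening panel accepts 7 and gives the (3S,4S) hydroxy ketone 8.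

**Route**

Step 1
Reactants: 1 1-bromo-3,5-dimethoxybenzene; 2 acetyl chloride
Product: 3 1-(2-bromo-4,6-dimethoxyphenyl)ethan-1-one
Conditions: SnCl4, CH2Cl2, −10 °C → rt
Reagents that add atoms: none
Why: Friedel–Crafts acylation goes para to one methoxy group and ortho to bromine, because the carbon between the two methoxy groups is more hindered (minor isomer removed by crystallization).

Step 2
Reactants: 3 aryl methyl ketone; 4 methyl 4-methoxybenzoate
Product: 5 1-(2-bromo-4,6-dimethoxyphenyl)-3-(4-methoxyphenyl)propane-1,3-dione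
Conditions: NaH, THF, reflux; then 1 M HCl
Reagents that add atoms: none
Why: Crossed Claisen condensation; only 3 can enolize, its own di-ortho-substituted carbonyl does not self-condense, and deprotonation of the 1,3-diketone drives the reaction.

Step 3
Reactants: 5 1,3-diketone; 6 methyl bromoacetate
Product: 7 methyl 3-(2-bromo-4,6-dimethoxybenzoyl)-4-(4-methoxyphenyl)-4-oxobutanoate (racemic; C-3 labile)
Conditions: K2CO3, acetone, 40 °C
Reagents that add atoms: none
Why: SN2 C-alkylation of the diketone with a reactive α-halo ester; the hindered product resists a second alkylation.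

Step 4
Reactants: 7 diketo ester
Product: 9 (4S,5S)-4-(2-bromo-4,6-dimethoxybenzoyl)-5-(4-methoxyphenyl)oxolan-2-one, via hydroxy ketone 8 (not isolated)
Conditions: ketoreductase (NADPH-dependent alcohol dehydrogenase), NADP+ (cat.), iPrOH, DMSO, KH2PO4/K2HPO4 buffer pH 7.0, 30 °C; then PPTS (cat.), CH2Cl2, rt
Reagents that add atoms: none
Why: Biocatalytic asymmetric ketone reduction with dynamic kinetic resolution: the enzyme reduces only the unhindered 4-methoxyphenyl ketone from one face (C-2'' S) and takes one enantiomer of the rapidly racemizing 1,3-dicarbonyl centre (C-3'' S), and the γ-hydroxy ester then closes to the trans lactone.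

Step 5
Reactants: 9 keto lactone
Product: 10 (4R,5S)-4-[(S)-(2-bromo-4,6-dimethoxyphenyl)(hydroxy)methyl]-5-(4-methoxyphenyl)oxolan-2-one
Conditions: NaBH4, CeCl3·7H2O, MeOH–THF, −40 → −10 °C
Reagents that add atoms: none
Why: Luche reduction; Felkin–Anh hydride delivery should give mainly the (S)-carbinol, the lactone survives at low temperature, the near-neutral medium avoids β-elimination of the lactone, and this carbinol centre is temporary (reoxidized in step 13).

Step 6
Reactants: 10 hydroxy lactone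
Product: 12 (3aS,4S,9bS)-7,9-dimethoxy-4-(4-methoxyphenyl)-3,3a,4,9b-tetrahydro-2H-furo[3,2-c]chromen-2-one, via isomeric hydroxy lactone 11 (not isolated)
Conditions: CuI (10 mol%), 3,4,7,8-tetramethyl-1,10-phenanthroline (20 mol%), Cs2CO3, toluene, 100 °C
Reagents that add atoms: none
Why: Intramolecular Ullmann-type C–O coupling; under carbonate the two γ-lactones interconvert by translactonization and only 11 has a free benzylic alkoxide placed for six-membered ring closure onto C–Br, so the mixture funnels to 12, and because the new bond is made at oxygen C-2'' keeps its configuration and the 2'',3''-cis relationship is fixed.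

Step 7
Reactants: 13 1,3-bis(benzyloxy)-5-bromobenzene
Product: 15 2,4-bis(benzyloxy)-6-bromobenzaldehyde, via iminium chloride 14 (not isolated)
Conditions: POCl3, DMF, 0 → 70 °C; then ice-water
Reagents that add atoms: N,N-dimethylformamide (CN(C)C=O); water (O)
Why: Vilsmeier–Haack formylation at the position para to one benzyloxy group and ortho to bromine, the same site selectivity as in step 1.

Step 8
Reactants: 12 tricyclic lactone; 15 aldehyde
Product: 17 (3S,3aS,4S,9bS)-3-[(R)-[2,4-bis(benzyloxy)-6-bromophenyl](hydroxy)methyl]-7,9-dimethoxy-4-(4-methoxyphenyl)-3,3a,4,9b-tetrahydro-2H-furo[3,2-c]chromen-2-one, via lithium enolate 16 (not isolated)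
Conditions: LiN(iPr)2, THF, −78 °C; then 15, −78 °C; AcOH quench at −78 °C
Reagents that add atoms: none
Why: Lithium enolate aldol addition; the aldehyde approaches the convex face of the cis-fused bicyclic enolate, anti to the chroman ring, which sets C-3 trans to C-2'', and the ring-locked E-enolate gives the anti carbinol through a Zimmerman–Traxler chair (the minor carbinol epimer is separated).

Step 9
Reactants: 17 aldol lactone
Product: 18 (2S,3R)-3-[2,4-bis(benzyloxy)-6-bromophenyl]-3-hydroxy-2-[(2S,3R,4S)-4-hydroxy-5,7-dimethoxy-2-(4-methoxyphenyl)-3,4-dihydro-2H-chromen-3-yl]-N-methoxy-N-methylpropanamide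
Conditions: MeNHOMe·HCl, iPrMgCl, THF, −20 → 0 °C; aq. NH4Cl
Reagents that add atoms: N,O-dimethylhydroxylamine hydrochloride (CNOC.Cl)
Why: Lactone aminolysis by the magnesium amide (Weinreb amide formation) opens the ring without touching a stereocentre and frees the C-4'' hydroxyl; the cold magnesium aldolate resists retro-aldol cleavage.

Step 10
Reactants: 18 Weinreb amide; 19 4-methoxyphenylmagnesium bromide
Product: 20 (2S,3R)-3-[2,4-bis(benzyloxy)-6-bromophenyl]-3-hydroxy-2-[(2S,3R,4S)-4-hydroxy-5,7-dimethoxy-2-(4-methoxyphenyl)-3,4-dihydro-2H-chromen-3-yl]-1-(4-methoxyphenyl)propan-1-one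
Conditions: THF, −20 → 0 °C; aq. NH4Cl at 0 °C
Reagents that add atoms: none
Why: Weinreb ketone synthesis; the Grignard reagent adds once and the ketone is unmasked only at the quench, so C-3 is never an enolizable centre in the presence of the basic reagent.

Step 11
Reactants: 20 β-hydroxy ketone
Product: 22 (1S,2R,3R)-3-[2,4-bis(benzyloxy)-6-bromophenyl]-2-[(2S,3R,4S)-4-hydroxy-5,7-dimethoxy-2-(4-methoxyphenyl)-3,4-dihydro-2H-chromen-3-yl]-1-(4-methoxyphenyl)propane-1,3-diol, via diethylborinate 21 (not isolated)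
Conditions: Et2BOMe, THF–MeOH (4:1), −78 °C; then NaBH4, −78 °C; MeOH co-evaporation
Reagents that add atoms: none
Why: Narasaka–Prasad reduction; boron ties the C-4 hydroxyl and the ketone into a six-membered chelate with all substituents equatorial, and axial hydride attack gives the 1,3-syn diol, i.e. C-2 (S), anti to the C-3 substituent.

Step 12
Reactants: 22 triol
Product: 23 (2S,3S,4R)-5,7-bis(benzyloxy)-3-[(2S,3R,4S)-4-hydroxy-5,7-dimethoxy-2-(4-methoxyphenyl)-3,4-dihydro-2H-chromen-3-yl]-2-(4-methoxyphenyl)-3,4-dihydro-2H-chromen-4-ol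
Conditions: CuI (10 mol%), 3,4,7,8-tetramethyl-1,10-phenanthroline (20 mol%), Cs2CO3, toluene, 110 °C
Reagents that add atoms: none
Why: Second intramolecular Ullmann-type etherification; only the C-2 hydroxyl can form a six-membered ring with the aryl bromide, the bond forms at oxygen so C-2 is retained (2,3-trans), and with no carbonyl present neither C-3 nor C-3'' can epimerize under the base.

Step 13
Reactants: 23 bis(chroman-4-ol)
Product: 24 (2S,3R)-5,7-bis(benzyloxy)-3-[(2S,3S)-5,7-dimethoxy-2-(4-methoxyphenyl)-4-oxo-3,4-dihydro-2H-chromen-3-yl]-2-(4-methoxyphenyl)-2,3-dihydro-4H-chromen-4-one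
Conditions: Dess–Martin periodinane, NaHCO3, CH2Cl2, 0 °C → rt
Reagents that add atoms: none
Why: Dess–Martin oxidation of both benzylic carbinols under buffered, non-enolizing conditions removes the two temporary stereocentres and leaves the cis C-3'' centre untouched.

Step 14
Reactants: 24 protected bis-flavanone
Product: 25 target (2S,3R)-5,7-dihydroxy-3-[(2S,3S)-5-hydroxy-7-methoxy-2-(4-methoxyphenyl)-4-oxo-3,4-dihydro-2H-chromen-3-yl]-2-(4-methoxyphenyl)-2,3-dihydro-4H-chromen-4-one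
Conditions: BCl3, pentamethylbenzene, CH2Cl2, −78 → 0 °C; then MeOH, aq. NaHCO3
Reagents that add atoms: none
Why: Lewis-acid ether cleavage; BCl3 with a benzyl-cation scavenger removes both benzyl ethers cold and, through chelation to the C-4'' carbonyl, only the peri 5''-methyl ether, while the non-chelated 7''- and 4'-methyl ethers stay.

**Compound list**

1 | 1-bromo-3,5-dimethoxybenzene | COc1cc(Br)cc(OC)c1 | starting material
2 | acetyl chloride | CC(Cl)=O | starting material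
3 | 1-(2-bromo-4,6-dimethoxyphenyl)ethan-1-one | CC(=O)c1c(Br)cc(OC)cc1OC | intermediate
4 | methyl 4-methoxybenzoate | COC(=O)c1ccc(OC)cc1 | starting material
5 | 1-(2-bromo-4,6-dimethoxyphenyl)-3-(4-methoxyphenyl)propane-1,3-dione | COc1ccc(cc1)C(=O)CC(=O)c1c(Br)cc(OC)cc1OC | intermediate
6 | methyl bromoacetate | COC(=O)CBr | starting material
7 | methyl 3-(2-bromo-4,6-dimethoxybenzoyl)-4-(4-methoxyphenyl)-4-oxobutanoate (racemic, labile) | COC(=O)CC(C(=O)c1ccc(OC)cc1)C(=O)c1c(Br)cc(OC)cc1OC | intermediate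
8 | methyl (3S,4S)-3-(2-bromo-4,6-dimethoxybenzoyl)-4-hydroxy-4-(4-methoxyphenyl)butanoate | COC(=O)C[C@@H]([C@H](O)c1ccc(OC)cc1)C(=O)c1c(Br)cc(OC)cc1OC | intermediate (not isolated)
9 | (4S,5S)-4-(2-bromo-4,6-dimethoxybenzoyl)-5-(4-methoxyphenyl)oxolan-2-one | O=C1C[C@H](C(=O)c2c(Br)cc(OC)cc2OC)[C@@H](c2ccc(OC)cc2)O1 | intermediate
10 | (4R,5S)-4-[(S)-(2-bromo-4,6-dimethoxyphenyl)(hydroxy)methyl]-5-(4-methoxyphenyl)oxolan-2-one | O=C1C[C@H]([C@H](O)c2c(Br)cc(OC)cc2OC)[C@@H](c2ccc(OC)cc2)O1 | intermediate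
11 | (4S,5S)-5-(2-bromo-4,6-dimethoxyphenyl)-4-[(S)-hydroxy(4-methoxyphenyl)methyl]oxolan-2-one | O=C1C[C@@H]([C@H](O)c2ccc(OC)cc2)[C@@H](c2c(Br)cc(OC)cc2OC)O1 | intermediate (not isolated)
12 | (3aS,4S,9bS)-7,9-dimethoxy-4-(4-methoxyphenyl)-3,3a,4,9b-tetrahydro-2H-furo[3,2-c]chromen-2-one | O=C1C[C@H]2[C@@H](c3ccc(OC)cc3)Oc3cc(OC)cc(OC)c3[C@H]2O1 | intermediate
13 | 1,3-bis(benzyloxy)-5-bromobenzene | Brc1cc(OCc2ccccc2)cc(OCc2ccccc2)c1 | starting material
14 | N-[2,4-bis(benzyloxy)-6-bromobenzylidene]-N-methylmethanaminium chloride | C[N+](C)=Cc1c(Br)cc(OCc2ccccc2)cc1OCc1ccccc1.[Cl-] | intermediate (not isolated)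
15 | 2,4-bis(benzyloxy)-6-bromobenzaldehyde | O=Cc1c(Br)cc(OCc2ccccc2)cc1OCc1ccccc1 | intermediate
16 | lithium enolate of lactone 12 | [Li+].[O-]C1=C[C@H]2[C@@H](c3ccc(OC)cc3)Oc3cc(OC)cc(OC)c3[C@H]2O1 | intermediate (not isolated)
17 | (3S,3aS,4S,9bS)-3-[(R)-[2,4-bis(benzyloxy)-6-bromophenyl](hydroxy)methyl]-7,9-dimethoxy-4-(4-methoxyphenyl)-3,3a,4,9b-tetrahydro-2H-furo[3,2-c]chromen-2-one | O=C1[C@H]([C@@H](O)c3c(Br)cc(OCc4ccccc4)cc3OCc3ccccc3)[C@H]2[C@@H](c3ccc(OC)cc3)Oc3cc(OC)cc(OC)c3[C@H]2O1 | intermediate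
18 | (2S,3R)-3-[2,4-bis(benzyloxy)-6-bromophenyl]-3-hydroxy-2-[(2S,3R,4S)-4-hydroxy-5,7-dimethoxy-2-(4-methoxyphenyl)-3,4-dihydro-2H-chromen-3-yl]-N-methoxy-N-methylpropanamide | CON(C)C(=O)[C@H]([C@@H](O)c1c(Br)cc(OCc2ccccc2)cc1OCc1ccccc1)[C@H]1[C@@H](c2ccc(OC)cc2)Oc2cc(OC)cc(OC)c2[C@H]1O | intermediate
19 | 4-methoxyphenylmagnesium bromide | COc1ccc([Mg]Br)cc1 | starting material
20 | (2S,3R)-3-[2,4-bis(benzyloxy)-6-bromophenyl]-3-hydroxy-2-[(2S,3R,4S)-4-hydroxy-5,7-dimethoxy-2-(4-methoxyphenyl)-3,4-dihydro-2H-chromen-3-yl]-1-(4-methoxyphenyl)propan-1-one | COc1ccc(cc1)C(=O)[C@H]([C@@H](O)c1c(Br)cc(OCc2ccccc2)cc1OCc1ccccc1)[C@H]1[C@@H](c2ccc(OC)cc2)Oc2cc(OC)cc(OC)c2[C@H]1O | intermediate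
21 | O-diethylboryl derivative of 20 at the C-4 hydroxyl | COc1ccc(cc1)C(=O)[C@H]([C@@H](OB(CC)CC)c1c(Br)cc(OCc2ccccc2)cc1OCc1ccccc1)[C@H]1[C@@H](c2ccc(OC)cc2)Oc2cc(OC)cc(OC)c2[C@H]1O | intermediate (not isolated)
22 | (1S,2R,3R)-3-[2,4-bis(benzyloxy)-6-bromophenyl]-2-[(2S,3R,4S)-4-hydroxy-5,7-dimethoxy-2-(4-methoxyphenyl)-3,4-dihydro-2H-chromen-3-yl]-1-(4-methoxyphenyl)propane-1,3-diol | COc1ccc(cc1)[C@@H](O)[C@H]([C@@H](O)c1c(Br)cc(OCc2ccccc2)cc1OCc1ccccc1)[C@H]1[C@@H](c2ccc(OC)cc2)Oc2cc(OC)cc(OC)c2[C@H]1O | intermediate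
23 | (2S,3S,4R)-5,7-bis(benzyloxy)-3-[(2S,3R,4S)-4-hydroxy-5,7-dimethoxy-2-(4-methoxyphenyl)-3,4-dihydro-2H-chromen-3-yl]-2-(4-methoxyphenyl)-3,4-dihydro-2H-chromen-4-ol | COc1ccc(cc1)[C@H]1Oc2cc(OCc3ccccc3)cc(OCc3ccccc3)c2[C@H](O)[C@@H]1[C@H]1[C@@H](c2ccc(OC)cc2)Oc2cc(OC)cc(OC)c2[C@H]1O | intermediate
24 | (2S,3R)-5,7-bis(benzyloxy)-3-[(2S,3S)-5,7-dimethoxy-2-(4-methoxyphenyl)-4-oxo-3,4-dihydro-2H-chromen-3-yl]-2-(4-methoxyphenyl)-2,3-dihydro-4H-chromen-4-one | COc1ccc([C@H]2Oc3cc(OCc4ccccc4)cc(OCc4ccccc4)c3C(=O)[C@@H]2[C@@H]2C(=O)c3c(OC)cc(OC)cc3O[C@@H]2c2ccc(OC)cc2)cc1 | intermediate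
25 | CNP0184936.3, (2S,3R)-5,7-dihydroxy-3-[(2S,3S)-5-hydroxy-7-methoxy-2-(4-methoxyphenyl)-4-oxo-3,4-dihydro-2H-chromen-3-yl]-2-(4-methoxyphenyl)-2,3-dihydro-4H-chromen-4-one | COc1ccc([C@H]2Oc3cc(O)cc(O)c3C(=O)[C@@H]2[C@@H]2C(=O)c3c(O)cc(OC)cc3O[C@@H]2c2ccc(OC)cc2)cc1 | target

**Step count and risks**

Total steps: 14. Longest linear sequence: 13 steps (steps 1–6 and 8–14); step 7 is a one-step side branch.

The benzylic alcohols 10–23 are acid-sensitive and should be purified on triethylamine-deactivated silica.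

Most likely to fail, step 4: the ketoreductase may not accept the bulky diketo ester 7 or may deliver the wrong C-3'' epimer. The fallback sets out from 6 and returns at 9; it gives the enzyme a small substrate and attaches the hindered aryl ketone afterwards. Purchased methyl 3-(4-methoxyphenyl)-3-oxopropanoate is alkylated with 6 (K2CO3, acetone) to dimethyl 2-(4-methoxybenzoyl)butanedioate F1. Ketoreductase reduction with dynamic kinetic resolution under the step 4 cofactor conditions, then PPTS, gives methyl (2S,3S)-2-(4-methoxyphenyl)-5-oxooxolane-3-carboxylate F2. LiOH, then HCl to relactonize, gives (2S,3S)-2-(4-methoxyphenyl)-5-oxooxolane-3-carboxylic acid F3. Oxalyl chloride with catalytic DMF gives (2S,3S)-2-(4-methoxyphenyl)-5-oxooxolane-3-carbonyl chloride F4. Friedel–Crafts acylation of 1 with F4 (SnCl4, CH2Cl2, −20 °C, same site selectivity as step 1) gives 9.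

Most likely to fail, step 6: the etherification depends on the minor lactone isomer 11 being reached and cyclizing faster than side reactions. The fallback sets out from 10 and returns at 12; it fixes the required hydroxyl by protection instead of lactone equilibration. Silylation of 10 (TBSOTf, 2,6-lutidine, −78 °C) gives (4S,5S)-4-[(S)-(2-bromo-4,6-dimethoxyphenyl)(tert-butyldimethylsilyloxy)methyl]-5-(4-methoxyphenyl)oxolan-2-one F5. Lactone opening with MeNHOMe·HCl and iPrMgCl gives (3S,4S)-3-[(S)-(2-bromo-4,6-dimethoxyphenyl)(tert-butyldimethylsilyloxy)methyl]-4-hydroxy-N-methoxy-4-(4-methoxyphenyl)-N-methylbutanamide F6. Buchwald etherification (Pd(OAc)2, 2-(di-tert-butylphosphino)-1,1'-binaphthyl, Cs2CO3, toluene, 80 °C) closes the pyran ring to 2-[(2S,3S,4S)-4-(tert-butyldimethylsilyloxy)-5,7-dimethoxy-2-(4-methoxyphenyl)-3,4-dihydro-2H-chromen-3-yl]-N-methoxy-N-methylacetamide F7. Tetrabutylammonium fluoride removes the silyl group and the freed alkoxide closes onto the amide to give 12.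

Most likely to fail, step 14: excess BCl3 could open or epimerize the cis 2'',3''-flavanone or attack the wrong methyl ether. The fallback sets out from 24 and returns at 25; it uses two milder stages. Hydrogenolysis (H2, Pd/C, EtOAc, rt) removes only the benzyl groups and gives (2S,3R)-3-[(2S,3S)-5,7-dimethoxy-2-(4-methoxyphenyl)-4-oxo-3,4-dihydro-2H-chromen-3-yl]-5,7-dihydroxy-2-(4-methoxyphenyl)-2,3-dihydro-4H-chromen-4-one F8. The chelated 5''-methyl ether alone is then cleaved with BCl3 (2 equiv, CH2Cl2, −78 → −20 °C) to give 25.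

**Further compounds**

F1 | step 4 | dimethyl 2-(4-methoxybenzoyl)butanedioate (racemic, labile) | COC(=O)CC(C(=O)OC)C(=O)c1ccc(OC)cc1
F2 | step 4 | methyl (2S,3S)-2-(4-methoxyphenyl)-5-oxooxolane-3-carboxylate | O=C1C[C@H](C(=O)OC)[C@@H](c2ccc(OC)cc2)O1
F3 | step 4 | (2S,3S)-2-(4-methoxyphenyl)-5-oxooxolane-3-carboxylic acid | O=C1C[C@H](C(=O)O)[C@@H](c2ccc(OC)cc2)O1
F4 | step 4 | (2S,3S)-2-(4-methoxyphenyl)-5-oxooxolane-3-carbonyl chloride | O=C1C[C@H](C(Cl)=O)[C@@H](c2ccc(OC)cc2)O1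
F5 | step 6 | (4S,5S)-4-[(S)-(2-bromo-4,6-dimethoxyphenyl)(tert-butyldimethylsilyloxy)methyl]-5-(4-methoxyphenyl)oxolan-2-one | O=C1C[C@H]([C@H](O[Si](C)(C)C(C)(C)C)c2c(Br)cc(OC)cc2OC)[C@@H](c2ccc(OC)cc2)O1
F6 | step 6 | (3S,4S)-3-[(S)-(2-bromo-4,6-dimethoxyphenyl)(tert-butyldimethylsilyloxy)methyl]-4-hydroxy-N-methoxy-4-(4-methoxyphenyl)-N-methylbutanamide | CON(C)C(=O)C[C@H]([C@H](O[Si](C)(C)C(C)(C)C)c1c(Br)cc(OC)cc1OC)[C@H](O)c1ccc(OC)cc1
F7 | step 6 | 2-[(2S,3S,4S)-4-(tert-butyldimethylsilyloxy)-5,7-dimethoxy-2-(4-methoxyphenyl)-3,4-dihydro-2H-chromen-3-yl]-N-methoxy-N-methylacetamide | CON(C)C(=O)C[C@H]1[C@@H](c2ccc(OC)cc2)Oc2cc(OC)cc(OC)c2[C@H]1O[Si](C)(C)C(C)(C)C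
F8 | step 14 | (2S,3R)-3-[(2S,3S)-5,7-dimethoxy-2-(4-methoxyphenyl)-4-oxo-3,4-dihydro-2H-chromen-3-yl]-5,7-dihydroxy-2-(4-methoxyphenyl)-2,3-dihydro-4H-chromen-4-one | COc1ccc([C@H]2Oc3cc(O)cc(O)c3C(=O)[C@@H]2[C@@H]2C(=O)c3c(OC)cc(OC)cc3O[C@@H]2c2ccc(OC)cc2)cc1
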